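**Retrosynthetic overview**
- The strategy rests on the C4(carbonyl)–C4a bond of pyranone ring C. C4a lies on ring A ortho to O1 and para to the C7 oxygen, the most nucleophilic carbon of a resorcinol diether. The chromone is therefore opened there to a 2-aryl-3-aryloxyacrylic acid.
- In that acid, the O1–C2 bond comes from vinylic substitution of an enol tosylate by 3-isopropoxyphenol. C2 comes from methyl formate, and C3/C4 come from an acetate unit coupled to a ring B bromide.
- Ring B with its dimethylpyran ring D is built from isovanillin by propargyl ether formation, Claisen/electrocyclisation, saturation, Baeyer–Villiger oxidation, O-isopropylation and bromination.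
- Ring order: D first (chromene, then masked as a chroman), then C by Friedel–Crafts closure onto ring A. DDQ restores the ring D alkene and BCl3 removes both isopropyl ethers at the end.

Key step: step 12

Assumption: the enol, its tosylate, the aryloxyacrylate ester and the derived acid are drawn as Z isomers (oxygen substituent cis to the carboxyl carbon). This is the geometry expected from a chelated enolate and from retentive vinylic substitution. Any E isomer would be carried on, because the geometry becomes mobile in the key step.

Step 1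
Reactants: 1 isovanillin (3-hydroxy-4-methoxybenzaldehyde); 2 3-chloro-3-methylbut-1-yne
Product: 3 4-methoxy-3-[(2-methylbut-3-yn-2-yl)oxy]benzaldehyde
Conditions: K2CO3, KI (cat.), CuI (cat.), DMF, 60 °C
Reagents that add atoms: none
Why: Copper-assisted Williamson-type O-alkylation of the phenoxide with the tertiary propargylic chloride is the standard entry to aryl 1,1-dimethylpropargyl ethers and leaves the aldehyde untouched.

Step 2
Reactants: 3 4-methoxy-3-[(2-methylbut-3-yn-2-yl)oxy]benzaldehyde
Product: 4 8-methoxy-2,2-dimethyl-2H-chromene-5-carbaldehyde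
Conditions: PhNEt2, 190 °C
Reagents that add atoms: none
Why: The aromatic propargyl Claisen rearrangement, followed by 1,5-hydrogen shift and oxa-6π electrocyclisation, can use only the free ortho carbon lying between the ether-bearing and formyl-bearing carbons, because the other ortho position carries the methoxy group, so ring D is fused in the required orientation.

Step 3
Reactants: 4 8-methoxy-2,2-dimethyl-2H-chromene-5-carbaldehyde
Product: 5 8-methoxy-2,2-dimethylchroman-5-carbaldehyde
Conditions: H2 (1 atm), 10% Pd/C, Ph2S (cat.), EtOAc, rt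
Reagents that add atoms: none
Why: Catalytic hydrogenation over sulfide-attenuated Pd/C should saturate the styrene-type C3=C4 bond and spare the aromatic aldehyde, which masks an alkene that would survive neither the peracid of step 4 nor the acid of step 12.

Step 4
Reactants: 5 8-methoxy-2,2-dimethylchroman-5-carbaldehyde
Product: 7 8-methoxy-2,2-dimethylchroman-5-ol, via aryl formate 6 (not isolated)
Conditions: mCPBA, CH2Cl2, 0 °C → rt; aq NaHCO3 wash, solvent switch; K2CO3 (0.2 equiv), MeOH, rt
Reagents that add atoms: mCPBA, O=C(OO)c1cccc(Cl)c1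
Why: In this Baeyer–Villiger (Dakin-type) oxidation the aryl group, enriched by the para methoxy group, migrates in preference to hydride, and the resulting formate is removed by base-catalysed methanolysis.

Step 5
Reactants: 7 8-methoxy-2,2-dimethylchroman-5-ol
Product: 8 5-isopropoxy-8-methoxy-2,2-dimethylchroman
Conditions: 2-bromopropane, K2CO3, DMF, 60 °C
Reagents that add atoms: 2-bromopropane, CC(C)Br
Why: Williamson ether synthesis installs an isopropyl ether, which tolerates Brønsted acid yet is later cleaved by BCl3 much faster than the methyl ether.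

Step 6
Reactants: 8 5-isopropoxy-8-methoxy-2,2-dimethylchroman
Product: 9 6-bromo-5-isopropoxy-8-methoxy-2,2-dimethylchroman
Conditions: NBS, MeCN, 0 °C → rt, dark
Reagents that add atoms: N-bromosuccinimide, O=C1CCC(=O)N1Br
Why: Electrophilic aromatic bromination should go to C6, which is ortho to the isopropoxy group and para to ring oxygen O1, whereas C7 is activated by only one oxygen.

Step 7
Reactants: 9 6-bromo-5-isopropoxy-8-methoxy-2,2-dimethylchroman; 10 (2-tert-butoxy-2-oxoethyl)zinc bromide (Reformatsky reagent, THF solution)
Product: 11 tert-butyl 2-(5-isopropoxy-8-methoxy-2,2-dimethylchroman-6-yl)acetate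
Conditions: Pd2(dba)3 (2 mol %), XPhos (8 mol %), THF, 65 °C
Reagents that add atoms: none
Why: In this Negishi-type α-arylation of a Reformatsky reagent, the bulky electron-rich biarylphosphine helps zerovalent palladium insert into the electron-rich ortho-substituted bromide, and the nearly neutral zinc enolate avoids ester self-condensation.

Step 8
Reactants: 11 tert-butyl 2-(5-isopropoxy-8-methoxy-2,2-dimethylchroman-6-yl)acetate
Product: 12 tert-butyl (Z)-3-hydroxy-2-(5-isopropoxy-8-methoxy-2,2-dimethylchroman-6-yl)acrylate (enol form of the α-formyl ester)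
Conditions: NaH, HCO2Me, THF, 0 °C → rt; aq HCl quench
Reagents that add atoms: methyl formate, COC=O
Why: The crossed Claisen condensation (C-formylation) of the arylacetate enolate with a non-enolisable formate is driven by formation of the stabilised sodium enolate, and the product should rest as the hydrogen-bonded Z enol.

Step 9
Reactants: 12 tert-butyl (Z)-3-hydroxy-2-(5-isopropoxy-8-methoxy-2,2-dimethylchroman-6-yl)acrylate
Product: 13 tert-butyl (Z)-2-(5-isopropoxy-8-methoxy-2,2-dimethylchroman-6-yl)-3-(tosyloxy)acrylate
Conditions: TsCl, N-methylimidazole, LiOH, CH2Cl2, 0 °C → rt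
Reagents that add atoms: 4-toluenesulfonyl chloride, Cc1ccc(cc1)S(=O)(=O)Cl
Why: In this enol O-sulfonylation lithium bridges the enolate and ester oxygens, so sulfonyl transfer catalysed by N-methylimidazole should fix the tosyloxy group cis to the ester.

Step 10
Reactants: 13 tert-butyl (Z)-2-(5-isopropoxy-8-methoxy-2,2-dimethylchroman-6-yl)-3-(tosyloxy)acrylate; 14 3-isopropoxyphenol
Product: 15 tert-butyl (Z)-3-(3-isopropoxyphenoxy)-2-(5-isopropoxy-8-methoxy-2,2-dimethylchroman-6-yl)acrylate
Conditions: K2CO3, DABCO (20 mol %), MeCN, rt → 40 °C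
Reagents that add atoms: none
Why: In this vinylic nucleophilic substitution by addition–elimination the phenoxide adds to the β-carbon and tosylate leaves, with the retention usual for a good nucleofuge on a singly activated alkene, while DABCO as nucleophilic catalyst steers attack to carbon and away from sulfur.

Step 11
Reactants: 15 tert-butyl (Z)-3-(3-isopropoxyphenoxy)-2-(5-isopropoxy-8-methoxy-2,2-dimethylchroman-6-yl)acrylate
Product: 16 (Z)-3-(3-isopropoxyphenoxy)-2-(5-isopropoxy-8-methoxy-2,2-dimethylchroman-6-yl)acrylic acid
Conditions: CF3CO2H–CH2Cl2 (1:3), 1,3-dimethoxybenzene (5 equiv), 0 °C → rt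
Reagents that add atoms: none
Why: Acidolysis of the tert-butyl ester by alkyl–oxygen cleavage frees the acid without hydroxide, which could expel the aryloxide by conjugate addition–elimination, and the added dimethoxybenzene traps the tert-butyl cation before it reaches rings A or B.

Step 12
Reactants: 16 (Z)-3-(3-isopropoxyphenoxy)-2-(5-isopropoxy-8-methoxy-2,2-dimethylchroman-6-yl)acrylic acid
Product: 18 7-isopropoxy-3-(5-isopropoxy-8-methoxy-2,2-dimethylchroman-6-yl)-4H-chromen-4-one, via acylium ion 17 (not isolated)
Conditions: P2O5–MeSO3H (1:10 w/w, Eaton's reagent), CH2Cl2, 0 °C → rt; ice/NaHCO3 quench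
Reagents that add atoms: none
Why: The dehydrating acid ionises the carboxyl group of 16 to acylium ion 17, whose charge is shared with the enol-ether oxygen in a ketene-oxocarbenium form, so the Cα=Cβ bond can rotate and any E isomer is funnelled into the reactive cis arrangement. The acylium carbon then attacks ring A at the carbon ortho to the vinyl-ether oxygen and para to the isopropoxy group, and proton loss from the arenium ion completes the C4–C4a bond; this is an intramolecular Friedel–Crafts acylation, the established way of turning 3-aryloxyacrylic acids into chromones. Ring C closes in a six-membered mode, 6-exo-dig at the acylium carbon with the arene carbon as internal nucleophile, and no stereocentre is formed. The selectivity required is between the two carbons ortho to O1: the one para to the isopropoxy group is both better activated and unhindered, while the one between the two oxygens is flanked on both sides, so the 7-oxygenated chromone should form and not the 5-oxygenated isomer. Chemoselectivity is secured by the substrate, since ring D is saturated, both phenol oxygens carry isopropyl groups that resist Brønsted acid at or below room temperature, and no carbon of ring B can reach the acylium centre in an unstrained ring.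

Step 13
Reactants: 18 7-isopropoxy-3-(5-isopropoxy-8-methoxy-2,2-dimethylchroman-6-yl)-4H-chromen-4-one
Product: 19 7-isopropoxy-3-(5-isopropoxy-8-methoxy-2,2-dimethyl-2H-chromen-6-yl)-4H-chromen-4-one
Conditions: DDQ, dry 1,4-dioxane, 100 °C
Reagents that add atoms: none
Why: In this DDQ dehydrogenation of a 2,2-dimethylchroman, hydride is taken from benzylic C4 of ring D, where the cation is stabilised by the two ortho oxygens (O1 and the 5-isopropoxy group), a C3 proton is then lost, and the protected phenols keep the hydroquinone-type ring B from being oxidised.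

Step 14
Reactants: 19 7-isopropoxy-3-(5-isopropoxy-8-methoxy-2,2-dimethyl-2H-chromen-6-yl)-4H-chromen-4-one
Product: 20 7-hydroxy-3-(5-hydroxy-8-methoxy-2,2-dimethyl-2H-chromen-6-yl)-4H-chromen-4-one (target)
Conditions: BCl3 (1 M in CH2Cl2, 4–5 equiv), CH2Cl2, −78 → 0 °C; aq NaHCO3 quench
Reagents that add atoms: none
Why: In this Lewis-acid ether cleavage BCl3 coordinates the ether oxygens and the secondary isopropyl groups depart as 2-chloropropane far faster than the methyl group can, so low temperature should free both phenols and keep the methyl ether and the ring D alkene.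

**Compound list**
1 | isovanillin (3-hydroxy-4-methoxybenzaldehyde) | COc1ccc(C=O)cc1O | starting material
2 | 3-chloro-3-methylbut-1-yne | CC(C)(Cl)C#C | starting material
3 | 4-methoxy-3-[(2-methylbut-3-yn-2-yl)oxy]benzaldehyde | COc1ccc(C=O)cc1OC(C)(C)C#C | intermediate
4 | 8-methoxy-2,2-dimethyl-2H-chromene-5-carbaldehyde | COc1ccc(C=O)c2c1OC(C)(C)C=C2 | intermediate
5 | 8-methoxy-2,2-dimethylchroman-5-carbaldehyde | COc1ccc(C=O)c2c1OC(C)(C)CC2 | intermediate
6 | 8-methoxy-2,2-dimethylchroman-5-yl formate (not isolated) | COc1ccc(OC=O)c2c1OC(C)(C)CC2 | intermediate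
7 | 8-methoxy-2,2-dimethylchroman-5-ol | COc1ccc(O)c2c1OC(C)(C)CC2 | intermediate
8 | 5-isopropoxy-8-methoxy-2,2-dimethylchroman | COc1ccc(OC(C)C)c2c1OC(C)(C)CC2 | intermediate
9 | 6-bromo-5-isopropoxy-8-methoxy-2,2-dimethylchroman | COc1cc(Br)c(OC(C)C)c2c1OC(C)(C)CC2 | intermediate
10 | (2-tert-butoxy-2-oxoethyl)zinc bromide | CC(C)(C)OC(=O)C[Zn]Br | starting material
11 | tert-butyl 2-(5-isopropoxy-8-methoxy-2,2-dimethylchroman-6-yl)acetate | COc1cc(CC(=O)OC(C)(C)C)c(OC(C)C)c2c1OC(C)(C)CC2 | intermediate
12 | tert-butyl (Z)-3-hydroxy-2-(5-isopropoxy-8-methoxy-2,2-dimethylchroman-6-yl)acrylate | CC(C)(C)OC(=O)/C(=C\O)c1cc(OC)c2OC(C)(C)CCc2c1OC(C)C | intermediate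
13 | tert-butyl (Z)-2-(5-isopropoxy-8-methoxy-2,2-dimethylchroman-6-yl)-3-(tosyloxy)acrylate | CC(C)(C)OC(=O)/C(=C\OS(=O)(=O)c1ccc(C)cc1)c1cc(OC)c2OC(C)(C)CCc2c1OC(C)C | intermediate
14 | 3-isopropoxyphenol | CC(C)Oc1cccc(O)c1 | starting material
15 | tert-butyl (Z)-3-(3-isopropoxyphenoxy)-2-(5-isopropoxy-8-methoxy-2,2-dimethylchroman-6-yl)acrylate | CC(C)(C)OC(=O)/C(=C\Oc1cccc(OC(C)C)c1)c1cc(OC)c2OC(C)(C)CCc2c1OC(C)C | intermediate
16 | (Z)-3-(3-isopropoxyphenoxy)-2-(5-isopropoxy-8-methoxy-2,2-dimethylchroman-6-yl)acrylic acid | OC(=O)/C(=C\Oc1cccc(OC(C)C)c1)c1cc(OC)c2OC(C)(C)CCc2c1OC(C)C | intermediate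
17 | acylium ion derived from 16 (not isolated) | [O+]#C/C(=C\Oc1cccc(OC(C)C)c1)c1cc(OC)c2OC(C)(C)CCc2c1OC(C)C | intermediate
18 | 7-isopropoxy-3-(5-isopropoxy-8-methoxy-2,2-dimethylchroman-6-yl)-4H-chromen-4-one | O=c1c(-c2cc(OC)c3OC(C)(C)CCc3c2OC(C)C)coc2cc(OC(C)C)ccc12 | intermediate
19 | 7-isopropoxy-3-(5-isopropoxy-8-methoxy-2,2-dimethyl-2H-chromen-6-yl)-4H-chromen-4-one | O=c1c(-c2cc(OC)c3OC(C)(C)C=Cc3c2OC(C)C)coc2cc(OC(C)C)ccc12 | intermediate
20 | 7-hydroxy-3-(5-hydroxy-8-methoxy-2,2-dimethyl-2H-chromen-6-yl)-4H-chromen-4-one | COc1cc(-c2coc3cc(O)ccc3c2=O)c(O)c2c1OC(C)(C)C=C2 | target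

**Total step count:** 14. **Longest linear sequence:** 14 steps (1 → 20). Compounds 2, 10 and 14 enter as purchased partners.

**Steps most likely to fail**

Step 12 (key ring closure).
- What may go wrong: the ortho isopropoxy oxygen of ring B may capture the acylium carbon in a five-membered mode and then lose its isopropyl group (dealkylative lactonisation). The strong acid may also strip isopropyl groups before C-acylation occurs.
- Fallback: it sets out from bromide 9 and comes back at chromone 18. It forms the C3–aryl bond by cross-coupling on a preformed chromone.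
- Miyaura borylation of 9 (B2pin2, PdCl2(dppf), KOAc, dioxane, 90 °C) would give the pinacol boronate F1.
- Separately, commercial 2,4-dihydroxyacetophenone would be alkylated at its non-chelated hydroxyl (2-bromopropane, K2CO3, acetone) to 1-(2-hydroxy-4-isopropoxyphenyl)ethan-1-one F2.
- Condensation with DMF dimethyl acetal would give the enaminone F3, and I2 in MeOH would cyclise it to 3-iodo-7-isopropoxychromen-4-one F4.
- Suzuki–Miyaura coupling of F1 with F4 (Pd(OAc)2, SPhos, K3PO4, toluene–water, 80 °C) would deliver 18.

Step 14 (final dealkylation).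
- What may go wrong: the Lewis acid or the HCl it releases may open or hydrochlorinate the 2,2-dimethylchromene. Chelation between O1 and the methoxy oxygen may cost the methyl group. The electron-poor 7-O-isopropyl ether may cleave too slowly at temperatures the alkene tolerates.
- Fallback: it sets out from chroman 18, before the alkene exists, and comes back at target 20.
- BCl3 (CH2Cl2, 0 °C → rt) on 18 would give the dihydroxy chroman isoflavone F5.
- Silylation (TBSCl, imidazole, DMF, or TBSOTf/2,6-lutidine for the flanked hydroxyl) would give the bis-silyl ether F6.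
- DDQ in dioxane would give the bis-silyl chromene F7.
- Buffered fluoride (Bu4NF, AcOH, THF, 0 °C) would release 20 under conditions harmless to the alkene and the methyl ether.

Step 10 (C–O bond to ring A).
- What may go wrong: the phenoxide may attack sulfur instead of carbon, transferring the sulfonyl group and regenerating the enolate. Addition to the acceptor may be slow, or reversible aryloxide addition may scramble the geometry.
- Fallback: it sets out from bromide 9 and phenol 14 and comes back at ester 15. The C–O bond is made first on an unhindered acceptor that carries no sulfonate, and the Cα–aryl bond is made afterwards.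
- tert-Butyl propiolate and Br2 (CH2Cl2, 0 °C) would give, by anti addition, tert-butyl (E)-2,3-dibromoacrylate F10.
- Phenol 14 with K2CO3 in MeCN would replace only the β-bromide, giving tert-butyl (E)-2-bromo-3-(3-isopropoxyphenoxy)acrylate F11, in which the aryloxy group is cis to the ester.
- Bromide 9 would be converted with n-BuLi (THF, −78 °C) to the aryllithium F8 and then with ZnCl2 to the arylzinc chloride F9.
- Base-free Negishi coupling of F9 with F11 (Pd2(dba)3, SPhos, THF, rt → 50 °C) proceeds with retention and would give 15 directly as the Z isomer.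

**Further compounds**
F1 | step 12 | 2-(5-isopropoxy-8-methoxy-2,2-dimethylchroman-6-yl)-4,4,5,5-tetramethyl-1,3,2-dioxaborolane | COc1cc(B3OC(C)(C)C(C)(C)O3)c(OC(C)C)c2c1OC(C)(C)CC2
F2 | step 12 | 1-(2-hydroxy-4-isopropoxyphenyl)ethan-1-one | CC(=O)c1ccc(OC(C)C)cc1O
F3 | step 12 | (E)-3-(dimethylamino)-1-(2-hydroxy-4-isopropoxyphenyl)prop-2-en-1-one | CN(C)/C=C/C(=O)c1ccc(OC(C)C)cc1O
F4 | step 12 | 3-iodo-7-isopropoxy-4H-chromen-4-one | CC(C)Oc1ccc2c(c1)occ(I)c2=O
F5 | step 14 | 7-hydroxy-3-(5-hydroxy-8-methoxy-2,2-dimethylchroman-6-yl)-4H-chromen-4-one | COc1cc(-c2coc3cc(O)ccc3c2=O)c(O)c2c1OC(C)(C)CC2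
F6 | step 14 | 7-(tert-butyldimethylsilyloxy)-3-[5-(tert-butyldimethylsilyloxy)-8-methoxy-2,2-dimethylchroman-6-yl]-4H-chromen-4-one | COc1cc(-c2coc3cc(O[Si](C)(C)C(C)(C)C)ccc3c2=O)c(O[Si](C)(C)C(C)(C)C)c2c1OC(C)(C)CC2
F7 | step 14 | 7-(tert-butyldimethylsilyloxy)-3-[5-(tert-butyldimethylsilyloxy)-8-methoxy-2,2-dimethyl-2H-chromen-6-yl]-4H-chromen-4-one | COc1cc(-c2coc3cc(O[Si](C)(C)C(C)(C)C)ccc3c2=O)c(O[Si](C)(C)C(C)(C)C)c2c1OC(C)(C)C=C2
F8 | step 10 | (5-isopropoxy-8-methoxy-2,2-dimethylchroman-6-yl)lithium | [Li]c1cc(OC)c2OC(C)(C)CCc2c1OC(C)C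
F9 | step 10 | (5-isopropoxy-8-methoxy-2,2-dimethylchroman-6-yl)zinc chloride | Cl[Zn]c1cc(OC)c2OC(C)(C)CCc2c1OC(C)C
F10 | step 10 | tert-butyl (E)-2,3-dibromoacrylate | CC(C)(C)OC(=O)/C(Br)=C\Br
F11 | step 10 | tert-butyl (E)-2-bromo-3-(3-isopropoxyphenoxy)acrylate | CC(C)(C)OC(=O)/C(Br)=C\Oc1cccc(OC(C)C)c1
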